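The reading times came first: ochre was to be read at 2.5 h and grey at 8.0 h, from the same charge.

the same everywhere: gas 0.57 mM (held); free catalyst 0.44 mol%
- midnight: left-handed substrate 8.7 mM; right-handed substrate 8.7 mM; run made earlier
- spring: left-handed substrate 20 mM; right-handed substrate 20 mM; run made earlier
- ochre: left-handed substrate 13 mM; right-handed substrate 13 mM; time 2.5 h
- grey: left-handed substrate 13 mM; right-handed substrate 13 mM; time 8.0 h

- which of the two ends with the higher excess of left-handed product over right-handed product in the product ("neither" if they lie within 2 percentage points) (ochre / grey / neither)
- excess of left-handed product over right-handed product in the product at the end, ochre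
- excess of left-handed product over right-handed product in the product at the end, grey

| run | time / h | left-handed product / % | right-handed product / % |
|---|---|---|---|
| midnight | 0.250 | 6.0 | 3.1 |
| midnight | 0.500 | 8.1 | 4.3 |
| midnight | 1.33 | 9.1 | 4.8 |
| midnight | 3.00 | 9.9 | 4.6 |
| spring | 0.833 | 19.3 | 10.3 |
| spring | 1.50 | 19.4 | 10.1 |
| spring | 2.50 | 20.4 | 9.5 |
| spring | 3.00 | 19.3 | 10.0 |

(readings scatter by 0.5 percentage points)

So the question was whether the extra time in grey changed the product. But the spring run held left-handed product at 19.3% at 0.833 h and 19.3% at 3.00 h, with about 29.6% of the charge as product, although 70.4% was not product. Midnight's left-handed product went from 9.1% at 1.33 h to 9.9% at 3.00 h. Ochre's charge lies between the two runs, and its reading at 2.5 h comes later than spring's first, so I took both flasks as read on the flat part.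

I therefore needed one number, the left share: the fraction of all product that is left-handed product, the selectivity written as a share. Pooling the four spring readings, which hold more product than midnight's last reading, I got 66.3%. The excess is that share minus the remaining share, so I reckoned 32.5% for both flasks.

The forecast said neither, with 33% for ochre and 33% for grey, each from 30.5% to 35%, slightly above my figure. Its ground was: “Once the catalyst is dead, the product is frozen.”

Ochre gave 35.1% and grey 35.1%, so the answer was neither. Grey's excess at 80.0 h was still 35.1%, with spent catalyst at 100% by 8.00 h.

    partner + free catalyst + left-handed substrate → free catalyst + left-handed product (k = 13000 M⁻² s⁻¹)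
    partner + free catalyst + right-handed substrate → free catalyst + right-handed product (k = 3.50 × 10⁵ M⁻² min⁻¹)
    left-handed substrate ⇌ right-handed substrate (k = 0.00910 min⁻¹)
    gas ⇌ partner, rate k4*(csat - [partner]) (kL = 53.0 min⁻¹)
    partner + free catalyst → spent catalyst (k = 140 M⁻¹ min⁻¹)
    partner → decomposed reagent (k = 0.0460 min⁻¹)

Ochre's product was 20.4% of the charge, and the left share made 13.5% of the charge left-handed product, against 13.8% in the flask. A neighbour flask, like grey but with 1.1 mol% of free catalyst, made 42.7% product, so the left share gave 28.3%, against 28.0% in that flask.

The runs were computed on assumed constants, noise included.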